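**Strategy**

Everything rests on the bond between C6 of the resorcylate ring A and C1 of the 2-oxononyl chain. C6 lies ortho to the depside carbonyl and meta to both ring-A oxygens, so it is addressed as an aryl bromide. The complete, benzyl-protected depside brominated at C6 is joined to the terminal (kinetic) trimethylsilyl enol ether of 2-nonanone by a palladium-catalysed, tributyltin-fluoride-mediated arylation, which delivers the whole chain as the free ketone in one neutral operation. Neutrality is the point: the ketone sits 1,5 to the aryl ester carbonyl, and any enolate would expel ring B as an isocoumarin forms. Hydrogenolysis of three benzyl groups then gives the target.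

Key step: step 9

Remark: the target has no stereocentre and no stereogenic double bond; it is achiral, so no step has to set or protect configuration.

**Route**

Step 1
Reactants: 1 5-bromoresorcinol (5-bromobenzene-1,3-diol)
Product: 2 1,3-bis(benzyloxy)-5-bromobenzene
Conditions: BnBr, K2CO3, DMF, 60 °C
Reagents that add atoms: benzyl bromide, BrCc1ccccc1
Why: Williamson ether synthesis on both phenoxides, which are far more nucleophilic at oxygen than at carbon under carbonate in DMF.

Step 2
Reactants: 2 1,3-bis(benzyloxy)-5-bromobenzene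
Product: 4 2,4-bis(benzyloxy)-6-bromobenzaldehyde, via iminium salt 3 (not isolated)
Conditions: POCl3, DMF, 0 → 70 °C; then ice-water
Reagents that add atoms: N,N-dimethylformamide, CN(C)C=O; water, O
Why: Vilsmeier–Haack formylation, in which the chloroiminium ion attacks para to one benzyloxy group and ortho to the other at the C–H next to bromine rather than the more hindered C–H between the two benzyloxy groups, and water hydrolyses iminium 3 to the aldehyde.

Step 3
Reactants: 4 2,4-bis(benzyloxy)-6-bromobenzaldehyde
Product: 5 2,4-bis(benzyloxy)-6-bromobenzoic acid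
Conditions: NaClO2, NaH2PO4, 2-methyl-2-butene, t-BuOH/THF/H2O, rt
Reagents that add atoms: sodium chlorite, [Na+].[O-][Cl]=O
Why: Pinnick oxidation, which tolerates a hindered, electron-rich aldehyde because the alkene scavenges hypochlorous acid before it can chlorinate the ring.

Step 4
Reactants: 6 5-heptylresorcinol (5-heptylbenzene-1,3-diol)
Product: 7 2-heptyl-4,6-dihydroxybenzoic acid
Conditions: methylmagnesium carbonate (2 M in DMF), 120 °C; then cold aq. HCl
Reagents that add atoms: methylmagnesium carbonate, COC(=O)O[Mg]OC
Why: Kolbe–Schmitt-type carboxylation, in which the magnesium phenoxide chelate should deliver CO2 ortho to one hydroxyl and para to the other (next to the heptyl chain), by analogy with 5-pentylresorcinol, and holds the salicylate as a chelate until acidification.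

Step 5
Reactants: 7 2-heptyl-4,6-dihydroxybenzoic acid
Product: 8 benzyl 2-heptyl-4,6-dihydroxybenzoate
Conditions: BnBr, KHCO3, DMF, rt
Reagents that add atoms: benzyl bromide, BrCc1ccccc1
Why: SN2 O-alkylation of the carboxylate, selective because hydrogen carbonate ionises the acid but not the phenols.

Step 6
Reactants: 5 2,4-bis(benzyloxy)-6-bromobenzoic acid; 8 benzyl 2-heptyl-4,6-dihydroxybenzoate
Product: 10 benzyl 4-{[2,4-bis(benzyloxy)-6-bromobenzoyl]oxy}-2-heptyl-6-hydroxybenzoate, via acid chloride 9 (not isolated)
Conditions: (COCl)2, cat. DMF, CH2Cl2, 0 °C → rt, concentrate; then 8, Et3N, cat. DMAP, CH2Cl2, 0 °C → rt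
Reagents that add atoms: none
Why: DMAP-catalysed acylation of a phenol by an acid chloride, selective for the 4-hydroxyl of 8 because the other hydroxyl is hydrogen-bonded to, and shielded by, the neighbouring benzyl ester.

Step 7
Reactants: 10 benzyl 4-{[2,4-bis(benzyloxy)-6-bromobenzoyl]oxy}-2-heptyl-6-hydroxybenzoate
Product: 11 benzyl 4-{[2,4-bis(benzyloxy)-6-bromobenzoyl]oxy}-2-heptyl-6-methoxybenzoate
Conditions: MeI, K2CO3, DMF, rt
Reagents that add atoms: iodomethane, CI
Why: Williamson O-methylation of the only free phenol, at a stage where the di-ortho-substituted depside carbonyl is shielded from carbonate and no enolisable ketone is yet present.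

Step 8
Reactants: 12 nonan-2-one
Product: 14 trimethyl(non-1-en-2-yloxy)silane, via lithium enolate 13 (not isolated)
Conditions: LDA, THF, −78 °C; then TMSCl, −78 °C → rt
Reagents that add atoms: chlorotrimethylsilane, C[Si](C)(C)Cl
Why: kinetic deprotonation of the methyl ketone at the less hindered methyl group followed by O-silylation fixes the terminal enol regiochemistry (kinetic silyl enol ether formation).

Step 9
Reactants: 11 benzyl 4-{[2,4-bis(benzyloxy)-6-bromobenzoyl]oxy}-2-heptyl-6-methoxybenzoate; 14 trimethyl(non-1-en-2-yloxy)silane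
Product: 16 benzyl 4-{[2,4-bis(benzyloxy)-6-(2-oxononyl)benzoyl]oxy}-2-heptyl-6-methoxybenzoate, via tin enolate 15 (not isolated)
Conditions: Pd2(dba)3 (cat.), P(t-Bu)3 (cat.), Bu3SnF, toluene, 85 °C
Reagents that add atoms: none
Why: Bu3SnF converts enol silane 14 into tributyltin enolate 15 with its terminal double bond intact, Pd(0)/P(t-Bu)3 inserts into the C6–Br bond of ring A, tin-to-palladium transmetalation gives an aryl–Pd–CH2C(O)C7H15 species, and reductive elimination forges the C6–CH2 bond. The closest known reaction type is the palladium-catalysed arylation of tin enolates, in its form as the Bu3SnF-mediated regiocontrolled α-arylation of trimethylsilyl enol ethers with aryl bromides. No ring is closed and no stereocentre is created. Regioselectivity for C1 over C3 of the nonanone is needed and is secured by the kinetic enol silane, because no base is present to equilibrate the enolate. Chemoselectivity is needed because the product is a benzylic ketone 1,5-related to the aryl ester carbonyl: a free enolate would O-acylate and expel ring B as its phenol, and a carbonate or carboxylate base would permit cyclising C–H arylation of ring B, both of which the neutral, fluoride-only medium should suppress. The benzyl ethers, benzyl ester, methyl ether and depside ester should be inert, since oxidative addition into the aryl C–Br bond is much faster than into any C–O bond at this temperature.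

Step 10
Reactants: 16 benzyl 4-{[2,4-bis(benzyloxy)-6-(2-oxononyl)benzoyl]oxy}-2-heptyl-6-methoxybenzoate
Product: 17 4-{[2,4-dihydroxy-6-(2-oxononyl)benzoyl]oxy}-2-heptyl-6-methoxybenzoic acid
Conditions: H2 (1 atm), 10% Pd/C, EtOAc, rt
Reagents that add atoms: none
Why: catalytic hydrogenolysis cleaves the two benzyl ethers and the benzyl ester under neutral conditions that leave the aliphatic ketone, the aryl ester and the methyl ether untouched.

**Compound list**

1 | 5-bromoresorcinol (5-bromobenzene-1,3-diol) | Oc1cc(O)cc(Br)c1 | starting material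
2 | 1,3-bis(benzyloxy)-5-bromobenzene | Brc1cc(OCc2ccccc2)cc(OCc2ccccc2)c1 | intermediate
3 | N-[2,4-bis(benzyloxy)-6-bromobenzylidene]-N-methylmethanaminium chloride (iminium salt) | C[N+](C)=Cc1c(Br)cc(OCc2ccccc2)cc1OCc1ccccc1.[Cl-] | intermediate (not isolated)
4 | 2,4-bis(benzyloxy)-6-bromobenzaldehyde | O=Cc1c(Br)cc(OCc2ccccc2)cc1OCc1ccccc1 | intermediate
5 | 2,4-bis(benzyloxy)-6-bromobenzoic acid | OC(=O)c1c(Br)cc(OCc2ccccc2)cc1OCc1ccccc1 | intermediate
6 | 5-heptylresorcinol (5-heptylbenzene-1,3-diol) | CCCCCCCc1cc(O)cc(O)c1 | starting material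
7 | 2-heptyl-4,6-dihydroxybenzoic acid | CCCCCCCc1cc(O)cc(O)c1C(=O)O | intermediate
8 | benzyl 2-heptyl-4,6-dihydroxybenzoate | CCCCCCCc1cc(O)cc(O)c1C(=O)OCc1ccccc1 | intermediate
9 | 2,4-bis(benzyloxy)-6-bromobenzoyl chloride (acid chloride) | ClC(=O)c1c(Br)cc(OCc2ccccc2)cc1OCc1ccccc1 | intermediate (not isolated)
10 | benzyl 4-{[2,4-bis(benzyloxy)-6-bromobenzoyl]oxy}-2-heptyl-6-hydroxybenzoate | CCCCCCCc1cc(OC(=O)c2c(Br)cc(OCc3ccccc3)cc2OCc2ccccc2)cc(O)c1C(=O)OCc1ccccc1 | intermediate
11 | benzyl 4-{[2,4-bis(benzyloxy)-6-bromobenzoyl]oxy}-2-heptyl-6-methoxybenzoate | CCCCCCCc1cc(OC(=O)c2c(Br)cc(OCc3ccccc3)cc2OCc2ccccc2)cc(OC)c1C(=O)OCc1ccccc1 | intermediate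
12 | nonan-2-one | CCCCCCCC(C)=O | starting material
13 | lithium non-1-en-2-olate (lithium enolate) | [Li]OC(=C)CCCCCCC | intermediate (not isolated)
14 | trimethyl(non-1-en-2-yloxy)silane | C=C(CCCCCCC)O[Si](C)(C)C | intermediate
15 | tributyl(non-1-en-2-yloxy)stannane (tin enolate) | C=C(CCCCCCC)O[Sn](CCCC)(CCCC)CCCC | intermediate (not isolated)
16 | benzyl 4-{[2,4-bis(benzyloxy)-6-(2-oxononyl)benzoyl]oxy}-2-heptyl-6-methoxybenzoate | CCCCCCCC(=O)Cc1cc(OCc2ccccc2)cc(OCc2ccccc2)c1C(=O)Oc1cc(CCCCCCC)c(C(=O)OCc2ccccc2)c(OC)c1 | intermediate
17 | 4-{[2,4-dihydroxy-6-(2-oxononyl)benzoyl]oxy}-2-heptyl-6-methoxybenzoic acid | CCCCCCCC(=O)Cc1cc(O)cc(O)c1C(=O)Oc1cc(CCCCCCC)c(C(=O)O)c(OC)c1 | target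

**Step count and risks**

Total step count: 10. Longest linear sequence: 7 steps (steps 1, 2, 3, 6, 7, 9, 10).

Steps most likely to fail:

1. Step 9. The benzylic ketone that forms is more acidic than nonan-2-one, so proton transfer to the tin enolate may be followed by intramolecular O-acylation with loss of the ring-B phenol. Alternatively, transmetalation or reductive elimination may stall at the ortho-acyl aryl–palladium centre and end in hydrodebromination. The fallback sets out from 11 and 14 and comes back at 16. Enol silane 14 is chlorinated with N-chlorosuccinimide (THF, 0 °C) to 1-chlorononan-2-one F1. Bromide 11 is then joined to F1 by a nickel-catalysed electroreductive cross-electrophile coupling (NiBr2(bpy) cat., Bu4NBF4, DMF, sacrificial zinc anode, constant current, 60 °C, slow addition of F1). Here the aryl–nickel species formed at the cathode captures the α-chloroketone, and neither a tin enolate nor a base is present.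

2. Step 4. Carboxylation may take place at the carbon between the two hydroxyls, and the product may lose CO2 again during acidic work-up. The fallback sets out from 6 and comes back at 7. Vilsmeier–Haack formylation (POCl3, DMF; aqueous hydrolysis) attacks para to one hydroxyl and should give 2-heptyl-4,6-dihydroxybenzaldehyde F2. Chlorite oxidation with a hypochlorite scavenger (NaClO2, sulfamic acid, aqueous dioxane, 0 °C) should then give 7.

3. Step 7. Alkylation of the hydrogen-bonded hydroxyl may be slow enough for carbonate or phenoxide to cleave or transfer the depside acyl group. The fallback sets out from 8 and comes back at 11. The non-chelated 4-hydroxyl of 8 is silylated (TIPSCl, imidazole, DMF, 0 °C) to benzyl 2-heptyl-6-hydroxy-4-[(triisopropylsilyl)oxy]benzoate F3. The remaining hydroxyl is methylated (MeI, K2CO3, acetone) to benzyl 2-heptyl-6-methoxy-4-[(triisopropylsilyl)oxy]benzoate F4. Fluoride (TBAF, AcOH, THF) releases benzyl 2-heptyl-4-hydroxy-6-methoxybenzoate F5. Acylation of F5 with acid chloride 9 (made from 5 as in step 6; Et3N, cat. DMAP, CH2Cl2) gives 11 directly, so the depside never meets base.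

Further compounds
F1 | step 9 | 1-chlorononan-2-one | CCCCCCCC(=O)CCl
F2 | step 4 | 2-heptyl-4,6-dihydroxybenzaldehyde | CCCCCCCc1cc(O)cc(O)c1C=O
F3 | step 7 | benzyl 2-heptyl-6-hydroxy-4-[(triisopropylsilyl)oxy]benzoate | CCCCCCCc1cc(O[Si](C(C)C)(C(C)C)C(C)C)cc(O)c1C(=O)OCc1ccccc1
F4 | step 7 | benzyl 2-heptyl-6-methoxy-4-[(triisopropylsilyl)oxy]benzoate | CCCCCCCc1cc(O[Si](C(C)C)(C(C)C)C(C)C)cc(OC)c1C(=O)OCc1ccccc1
F5 | step 7 | benzyl 2-heptyl-4-hydroxy-6-methoxybenzoate | CCCCCCCc1cc(O)cc(OC)c1C(=O)OCc1ccccc1
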